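## Structural features

Salimabromide is a tetracycle on a benzo-fused bicyclo[4.3.1]decane. The seven-membered carbocycle is labelled C1–C7 here: C1 = CH carrying the lactone carbonyl C8, C2 = benzylic CH, C3 = CH–O, C4 = ketone, C5=C6 = enone alkene, C7 = methyl-bearing quaternary carbon. It is bridged from C2 to C7 by two ortho arene carbons and the benzylic CMe2 carbon C9, which closes the tetralin ring (C2, C1, C7, C9 and two arene carbons). A γ-lactone (C1–C8(=O)–O–C3) spans C1 and C3 on the ring face opposite the arene bridge. The four stereocentres C3–C2–C1–C7 are contiguous (3S, 2S, 1R, 7R in these labels), and quaternary C7 lies between tertiary C1 and fully substituted C9. The arene is pentasubstituted, with ethyl flanked by two bromines. Fragile groups are the α-acyloxy enone (Michael acceptor, base-sensitive), C1–H α to the lactone, and the aryl bromides, which do not tolerate aryl-metal or Pd(0) chemistry. Once the rings are closed the relative configuration is forced, so the real difficulty is the seven-membered ring together with the C1/C7 pair in the correct absolute sense. The key step exploits the fact that C7 is allylic to C5=C6 and vicinal to C1, which is α to carboxyl C8. The unit C8(=O)–C1–C7–C6=C5 is the retron of an ester-enolate Claisen rearrangement whose ester oxygen sat on C5, and tying C5–O–C8 into a lactone makes that rearrangement close the seven-membered ring.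

## Logic of the disconnections

26 ⇒ 25. The two aryl C–Br bonds are cut first. Bromine-free arenes tolerate the organomagnesium, copper and cationic steps and are more nucleophilic in the ring closure; the arene fragment simplifies to purchasable 17. The forward step must brominate both positions ortho to ethyl and leave the enone alone.

25 ⇒ 23. The bond from C9 to the arene carbon para to ethyl is cut, which opens the tetralin ring. C9 becomes the tertiary cation of an isopropenyl group on C7, and the arene becomes a plain substituent on C2. The forward cyclialkylation must outrun 1,2-shifts; the lactone bridge of 23 holds aryl and isopropenyl syn on the seven-membered ring.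

23 ⇒ 22. The lactone C8–O bond is cut to a hydroxy ester. This removes the bridged bicycle and requires only that C3–OH and the C1 ester be cis.

22 ⇒ 19. The C3–O bond is cut to a silyl enol ether. Oxygen is delivered to C3 from the face opposite the C2 aryl group, so C3 is relayed from C2.

19 ⇒ 16 + 17. The C2–aryl bond is cut. C2 is a β-carbon of the cross-conjugated dienone 16, so the arene enters by conjugate addition, anti to the C1 ester, and the enolate is kept for the C3 oxygenation. The step must choose C2 over the neopentyl β-carbon C6 and must not deprotonate C1.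

16 ⇒ 15 ⇒ 14. The C4=O bond is cut to the doubly allylic methylene of a 1,4-cycloheptadiene, and the methyl ester is traced to acid 14. The forward oxidation must select C4–H over C1–H.

14 ⇒ 11 (key). The C1–C7 bond is cut and C5–O is reconnected, giving the seven-membered lactone 11 with a Z-dienyl group on its single stereocentre C5. One sentence: an Ireland–Claisen rearrangement of the silyl ketene acetal of alkenyl lactone 11 turns the lactone into cycloheptadiene acid 14. The carbocycle, the C5=C6 alkene, the C8 carboxyl and both C1 and C7 arise together. The forward step must pass through a boat with the isopropenyl group on the inner position.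

11 ⇒ 9 + 10. The C7–C9 sp2–sp2 bond is cut to a Z-vinyl iodide and stannane 10. The isopropenyl group is the latent C9 cation, and its position cis to C5 is what the Claisen turns into the C7 configuration.

9 ⇒ 8 ⇒ 6 + 7. The C2=C3 ring alkene is cut (ring-closing metathesis), then the C8–O ester bond. The same alkene later serves as the enone for arylation and oxygenation. The metathesis must leave the iodoalkene alone.

6 ⇒ 4 ⇒ 1 + 2. The C7–I and C6–H bonds are cut to the alkyne of 4 (hydroxyl-directed trans-hydroalumination fixes the geometry). The C4–C5 bond is then cut to aldehyde 1 and allylborane 2, the only step in which a reagent sets a stereocentre.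

## Other disconnections considered

Alternative 1: the first that comes to mind. Build the tetralin by Friedel–Crafts cyclialkylation, then cut C5=C6 and close the cycloheptenone by ring-closing metathesis of diene A1. Every stereocentre of A1, including quaternary C7 wedged between C1 and C9, must be installed by separate operations on a crowded tetralin. The metathesis has to engage a neopentyl vinyl group with an enone. The chosen plan makes C1 and C7 in one pericyclic step and relays C2 and C3 from them.

Alternative 2: cut C2–C3 and C6–C7 and form the bicyclo[4.3.1] core by a (4+3) cycloaddition of the oxyallyl cation from bromotetralone A2 with furan, giving adduct A3. C1 arrives as a bridging ketone that would need one-carbon homologation at the most hindered carbon. The furan oxygen lands on both C3 and C6 and must be removed from C6 and a ketone placed at C4. Nothing fixes the absolute configuration of C7. The number of corrective steps outweighs the one-step core construction.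

Alternative 3: cut C1–C2 and C3–C8. An intramolecular ketene–styrene [2+2] from acid chloride A4 gives cyclobutanone A5, then Baeyer–Villiger oxidation to the lactone and late closure of the seven-membered ring. The quaternary C7 next to CMe2Ar must already be enantioenriched in an open chain, so the hardest stereocentre is not solved by the key step. The oxygen insertion must distinguish two secondary α-carbons. The seven-membered ring is still open afterwards.

Key step: step 6

Remark (assumption): 1 and 2 are taken as purchased materials (1 is also available from its commercial diethyl acetal); the locants C1–C9 in the Why lines are the target labels defined above.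

## Steps

Step 1
Reactants: 1 but-2-ynal; 2 (−)-B-allyldiisopinocampheylborane
Product: 4 (4S)-hept-1-en-5-yn-4-ol, via hept-1-en-5-yn-4-yl diisopinocampheylborinate 3 (not isolated)
Conditions: 2 (1.1 equiv), Et2O, −78 °C; then 3 M NaOH, 30% H2O2, 0 °C → rt
Reagents that add atoms: none
Why: Brown allylboration through a closed chair transition state; the isopinocampheyl groups of 2 (from (+)-α-pinene) should direct allyl transfer to the Si face of the aldehyde and give the (S)-carbinol, which is C5 of the target labels and the only stereocentre set by a reagent. Oxidative work-up cleaves borinate 3.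

Step 2
Reactants: 4 (4S)-hept-1-en-5-yn-4-ol
Product: 6 (4S,5Z)-6-iodohepta-1,5-dien-4-ol, via cyclic sodium vinylalanate 5 (not isolated)
Conditions: Red-Al (1.5 equiv), THF, 0 °C → rt; then I2, THF, −78 → 0 °C; aq. Rochelle salt
Reagents that add atoms: iodine, II
Why: Hydroxyl-directed trans-hydroalumination of a propargylic alcohol: hydride goes to the proximal alkyne carbon and aluminium to the distal one inside the five-membered alanate 5, so iodine (introduced with retention) ends cis to the carbinol carbon. This Z geometry is what the key step converts into the C7 configuration; the terminal alkene is inert.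

Step 3
Reactants: 6 (4S,5Z)-6-iodohepta-1,5-dien-4-ol; 7 but-3-enoic acid
Product: 8 (4S,5Z)-6-iodohepta-1,5-dien-4-yl but-3-enoate
Conditions: DCC, DMAP (5 mol%), CH2Cl2, −10 → 0 °C
Reagents that add atoms: none
Why: Steglich esterification; low temperature and little DMAP should keep the β,γ-unsaturated acyl group out of conjugation, and the carbinol stereocentre is not touched.

Step 4
Reactants: 8 (4S,5Z)-6-iodohepta-1,5-dien-4-yl but-3-enoate
Product: 9 (7S)-7-[(1Z)-2-iodoprop-1-en-1-yl]-6,7-dihydrooxepin-2(3H)-one
Conditions: Grubbs II (5 mol%), 1,4-benzoquinone (10 mol%), CH2Cl2 (2 mM), 40 °C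
Reagents that add atoms: none
Why: Ring-closing metathesis of the two monosubstituted alkenes should give the seven-membered β,γ-unsaturated lactone with the cis C2=C3 bond; the trisubstituted iodoalkene is too hindered and electron-poor to enter the cycle. High dilution favours closure and benzoquinone suppresses alkene migration.

Step 5
Reactants: 9 (7S)-7-[(1Z)-2-iodoprop-1-en-1-yl]-6,7-dihydrooxepin-2(3H)-one; 10 tributyl(prop-1-en-2-yl)stannane
Product: 11 (7S)-7-[(1Z)-2,3-dimethylbuta-1,3-dien-1-yl]-6,7-dihydrooxepin-2(3H)-one
Conditions: Pd2(dba)3 (2.5 mol%), AsPh3 (10 mol%), CuI (10 mol%), NMP, rt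
Reagents that add atoms: none
Why: Stille coupling with retention of alkene geometry places the isopropenyl group (future C9) cis to C5. Neutral conditions at room temperature spare the β,γ-unsaturated lactone, and oxidative addition into C–I should be much faster than ionisation of the allylic ester.

Step 6
Reactants: 11 (7S)-7-[(1Z)-2,3-dimethylbuta-1,3-dien-1-yl]-6,7-dihydrooxepin-2(3H)-one
Product: 14 (1R,7R)-7-methyl-7-(prop-1-en-2-yl)cyclohepta-2,5-diene-1-carboxylic acid, via cyclic trimethylsilyl ketene acetal 12 (not isolated), via trimethylsilyl ester 13 (not isolated)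
Conditions: LDA (1.2 equiv), TMSCl/Et3N (premixed), THF, −78 °C → rt; then PhMe, 80 °C; pH 5 aqueous buffer
Reagents that add atoms: none
Why: LDA removes a C1–H (α to the lactone carbonyl and allylic) and the dienolate is O-silylated in situ to 12, whose allyl vinyl ether unit C1=C8–O–C5–C6=C7 undergoes a concerted [3,3] shift that forms C1–C7 and breaks C5–O to give 13, hydrolysed on work-up. The closest known reaction type is the Ireland–Claisen rearrangement of silyl ketene acetals of alkenyl lactones to cycloalkene carboxylic acids. The ring closed is the seven-membered carbocycle C1–C7, formed by C1–C7 bonding through a bicyclo[3.2.2]-like transition state, with the new C5=C6 bond necessarily cis. Because the tether C2–C3–C4 links the two termini of the pericyclic array, only the boat is geometrically possible. C1 is controlled by the C5 stereocentre, which holds the dienyl group over one face of the ketene acetal, so (5S) should give (1R). C7 is controlled by the Z geometry of C6=C7 within the enforced boat: the inner isopropenyl group ends trans to the carboxyl group and the outer methyl cis, giving (7R), so one carbinol centre is transferred to a tertiary–quaternary pair. The step needs bonding at the α-carbon of the dienolate and rearrangement faster than decomposition; the first is secured because only C1 can reach C7, and the second is helped because the planar inner isopropenyl group lies under the flat sp2 C2–H of the tether, not under a substituted sp3 carbon. The buffered work-up avoids acid-induced lactonisation of the carboxyl group onto the isopropenyl group.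

Step 7
Reactants: 14 (1R,7R)-7-methyl-7-(prop-1-en-2-yl)cyclohepta-2,5-diene-1-carboxylic acid
Product: 15 methyl (1R,7R)-7-methyl-7-(prop-1-en-2-yl)cyclohepta-2,5-diene-1-carboxylate
Conditions: TMSCHN2, PhMe/MeOH 4:1, 0 °C
Reagents that add atoms: (trimethylsilyl)diazomethane, C[Si](C)(C)C=[N+]=[N-]
Why: O-Methylation of the acid under neutral conditions, so C1 is not epimerised and no acid is present that could cyclise the carboxyl group onto the isopropenyl group.

Step 8
Reactants: 15 methyl (1R,7R)-7-methyl-7-(prop-1-en-2-yl)cyclohepta-2,5-diene-1-carboxylate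
Product: 16 methyl (1R,7R)-7-methyl-4-oxo-7-(prop-1-en-2-yl)cyclohepta-2,5-diene-1-carboxylate
Conditions: CrO3, 3,5-dimethylpyrazole, CH2Cl2, −20 °C
Reagents that add atoms: chromium trioxide, O=[Cr](=O)=O
Why: Cr(VI) allylic oxidation at the only doubly allylic methylene (C4), the same type as oxidation of 3,3-disubstituted 1,4-cyclohexadienes to cross-conjugated dienones. C1–H is α to the ester (polarity-mismatched for an electrophilic oxidant) and neopentyl, and C7 carries no hydrogen.

Step 9
Reactants: 16 methyl (1R,7R)-7-methyl-4-oxo-7-(prop-1-en-2-yl)cyclohepta-2,5-diene-1-carboxylate; 17 1-bromo-3-ethylbenzene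
Product: 19 methyl (1R,2S,7R)-2-(3-ethylphenyl)-7-methyl-7-(prop-1-en-2-yl)-4-[(trimethylsilyl)oxy]cyclohepta-3,5-diene-1-carboxylate, via 3-ethylphenylmagnesium bromide 18 (not isolated)
Conditions: 17, Mg, THF, rt; then CuBr·SMe2 (15 mol%), TMSCl (2 equiv), 16, THF, −78 °C; Et3N, cold NaHCO3 work-up
Reagents that add atoms: chlorotrimethylsilane, C[Si](C)(C)Cl
Why: Copper-catalysed, TMSCl-accelerated conjugate addition of the aryl Grignard reagent; of the two β-carbons, C6 is neopentyl, so the aryl group should go to C2. Addition anti to the adjacent C1 ester (the usual trans selectivity for γ-substituted cycloalkenones) sets C2 as S, and the enolate is trapped as the silyl dienol ether.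

Step 10
Reactants: 19 methyl (1R,2S,7R)-2-(3-ethylphenyl)-7-methyl-7-(prop-1-en-2-yl)-4-[(trimethylsilyl)oxy]cyclohepta-3,5-diene-1-carboxylate
Product: 22 methyl (1R,2S,3S,7R)-2-(3-ethylphenyl)-3-hydroxy-7-methyl-4-oxo-7-(prop-1-en-2-yl)cyclohept-5-ene-1-carboxylate, via silyloxy epoxide 20 (not isolated), via alpha-silyloxy ketone 21 (not isolated)
Conditions: mCPBA (1.05 equiv), NaHCO3, CH2Cl2, −20 °C; then 1 M HCl, THF, 0 °C
Reagents that add atoms: 3-chloroperbenzoic acid, OOC(=O)c1cccc(Cl)c1
Why: Rubottom oxidation: the peracid epoxidises the electron-rich enol ether bond C3=C4 on the face anti to the neighbouring aryl group (cis to the C1 ester) to give 20; ring opening with 1,4-silyl shift gives 21, and dilute acid frees the alcohol, setting C3 as S. With one equivalent at low temperature the isopropenyl and enone alkenes should react far more slowly.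

Step 11
Reactants: 22 methyl (1R,2S,3S,7R)-2-(3-ethylphenyl)-3-hydroxy-7-methyl-4-oxo-7-(prop-1-en-2-yl)cyclohept-5-ene-1-carboxylate
Product: 23 (1R,2R,6S,9S)-9-(3-ethylphenyl)-2-methyl-2-(prop-1-en-2-yl)-7-oxabicyclo[4.2.1]non-3-ene-5,8-dione
Conditions: PPTS (10 mol%), PhMe, 4 Å MS, 90 °C
Reagents that add atoms: none
Why: Acid-catalysed transesterification of the cis-1,3 hydroxy ester to the bridged γ-lactone, driven by loss of methanol. PPTS is too weak to protonate the isopropenyl group, and once C3 is a bridgehead it can no longer epimerise.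

Step 12
Reactants: 23 (1R,2R,6S,9S)-9-(3-ethylphenyl)-2-methyl-2-(prop-1-en-2-yl)-7-oxabicyclo[4.2.1]non-3-ene-5,8-dione
Product: 25 didebromosalimabromide (the tetracycle of the target lacking both bromine atoms), via tertiary carbocation 24 (not isolated)
Conditions: TfOH (0.2–1 equiv), HFIP/CH2Cl2, 0 °C → rt
Reagents that add atoms: none
Why: Markovnikov protonation of the isopropenyl group gives cation 24 at C9, which alkylates the arene para to ethyl and ortho to the C2 attachment in a six-membered closure (intramolecular Friedel–Crafts alkylation). The lactone bridge holds the aryl group and the cation syn on the seven-membered ring, and 1,2-shifts from C7 would put charge next to the enone or the lactone carbonyl. No new stereocentre is formed.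

Step 13
Reactants: 25 didebromosalimabromide
Product: 26 salimabromide
Conditions: DBDMH (1.1 equiv), TfOH (10 mol%), CH2Cl2, 0 °C → rt, dark
Reagents that add atoms: 1,3-dibromo-5,5-dimethylhydantoin, CC1(C)N(Br)C(=O)N(Br)C1=O
Why: Electrophilic aromatic bromination: the two positions ortho to ethyl are each activated by two alkyl groups, whereas the third free position is activated by one and is flanked by the CMe2 group. The enone alkene is electron-poor, C3–H cannot enolise (bridgehead), and exclusion of light avoids benzylic radical bromination.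

## Compound list

1 | but-2-ynal | CC#CC=O | starting material
2 | (−)-B-allyldiisopinocampheylborane (Ipc groups from (+)-α-pinene) | C=CCB([C@@H]1C[C@@H]2C[C@H]([C@H]1C)C2(C)C)[C@@H]1C[C@@H]2C[C@H]([C@H]1C)C2(C)C | starting material
3 | (4S)-hept-1-en-5-yn-4-yl diisopinocampheylborinate | C=CC[C@H](OB([C@@H]1C[C@@H]2C[C@H]([C@H]1C)C2(C)C)[C@@H]1C[C@@H]2C[C@H]([C@H]1C)C2(C)C)C#CC | intermediate
4 | (4S)-hept-1-en-5-yn-4-ol | C=CC[C@H](O)C#CC | intermediate
5 | sodium salt of the five-membered cyclic vinylalanate (O–Al–C=C–C ring, Al cis to the carbinol carbon, two 2-methoxyethoxy ligands, S at the carbinol carbon) | C=CC[C@@H]1O[Al-](OCCOC)(OCCOC)C(C)=C1.[Na+] | intermediate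
6 | (4S,5Z)-6-iodohepta-1,5-dien-4-ol | C=CC[C@H](O)/C=C(/C)I | intermediate
7 | but-3-enoic acid | C=CCC(=O)O | starting material
8 | (4S,5Z)-6-iodohepta-1,5-dien-4-yl but-3-enoate | C=CC[C@H](OC(=O)CC=C)/C=C(/C)I | intermediate
9 | (7S)-7-[(1Z)-2-iodoprop-1-en-1-yl]-6,7-dihydrooxepin-2(3H)-one | O=C1CC=CC[C@@H](/C=C(/C)I)O1 | intermediate
10 | tributyl(prop-1-en-2-yl)stannane | CCCC[Sn](CCCC)(CCCC)C(C)=C | starting material
11 | (7S)-7-[(1Z)-2,3-dimethylbuta-1,3-dien-1-yl]-6,7-dihydrooxepin-2(3H)-one | O=C1CC=CC[C@@H](/C=C(/C)C(C)=C)O1 | intermediate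
12 | (7S)-7-[(1Z)-2,3-dimethylbuta-1,3-dien-1-yl]-2-[(trimethylsilyl)oxy]-6,7-dihydrooxepine | C[Si](C)(C)OC1=CC=CC[C@@H](/C=C(/C)C(C)=C)O1 | intermediate
13 | trimethylsilyl (1R,7R)-7-methyl-7-(prop-1-en-2-yl)cyclohepta-2,5-diene-1-carboxylate | C[Si](C)(C)OC(=O)[C@@H]1C=CCC=C[C@@]1(C)C(C)=C | intermediate
14 | (1R,7R)-7-methyl-7-(prop-1-en-2-yl)cyclohepta-2,5-diene-1-carboxylic acid | OC(=O)[C@@H]1C=CCC=C[C@@]1(C)C(C)=C | intermediate
15 | methyl (1R,7R)-7-methyl-7-(prop-1-en-2-yl)cyclohepta-2,5-diene-1-carboxylate | COC(=O)[C@@H]1C=CCC=C[C@@]1(C)C(C)=C | intermediate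
16 | methyl (1R,7R)-7-methyl-4-oxo-7-(prop-1-en-2-yl)cyclohepta-2,5-diene-1-carboxylate | COC(=O)[C@@H]1C=CC(=O)C=C[C@@]1(C)C(C)=C | intermediate
17 | 1-bromo-3-ethylbenzene | CCc1cccc(Br)c1 | starting material
18 | 3-ethylphenylmagnesium bromide | CCc1cccc([Mg]Br)c1 | intermediate
19 | methyl (1R,2S,7R)-2-(3-ethylphenyl)-7-methyl-7-(prop-1-en-2-yl)-4-[(trimethylsilyl)oxy]cyclohepta-3,5-diene-1-carboxylate | COC(=O)[C@@H]1[C@@H](c2cccc(CC)c2)C=C(O[Si](C)(C)C)C=C[C@@]1(C)C(C)=C | intermediate
20 | 3,4-epoxide of 19 (epoxide oxygen on the ring face opposite the C2 aryl group, cis to the C1 ester) | COC(=O)[C@@H]1[C@@H](c2cccc(CC)c2)[C@@H]3O[C@]3(O[Si](C)(C)C)C=C[C@@]1(C)C(C)=C | intermediate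
21 | methyl (1R,2S,3S,7R)-2-(3-ethylphenyl)-7-methyl-4-oxo-7-(prop-1-en-2-yl)-3-[(trimethylsilyl)oxy]cyclohept-5-ene-1-carboxylate | COC(=O)[C@@H]1[C@@H](c2cccc(CC)c2)[C@H](O[Si](C)(C)C)C(=O)C=C[C@@]1(C)C(C)=C | intermediate
22 | methyl (1R,2S,3S,7R)-2-(3-ethylphenyl)-3-hydroxy-7-methyl-4-oxo-7-(prop-1-en-2-yl)cyclohept-5-ene-1-carboxylate | COC(=O)[C@@H]1[C@@H](c2cccc(CC)c2)[C@H](O)C(=O)C=C[C@@]1(C)C(C)=C | intermediate
23 | (1R,2R,6S,9S)-9-(3-ethylphenyl)-2-methyl-2-(prop-1-en-2-yl)-7-oxabicyclo[4.2.1]non-3-ene-5,8-dione | CCc1cccc(c1)[C@H]1[C@@H]2OC(=O)[C@H]1[C@@](C)(C=CC2=O)C(C)=C | intermediate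
24 | tertiary carbocation at C9 formed from 23 by protonation of the isopropenyl group | CCc1cccc(c1)[C@H]1[C@@H]2OC(=O)[C@H]1[C@@](C)(C=CC2=O)[C+](C)C | intermediate
25 | didebromosalimabromide (target tetracycle without the two bromine atoms; C1 R, C2 S, C3 S, C7 R) | CCc1ccc2c(c1)[C@H]1[C@@H]3OC(=O)[C@H]1[C@@](C)(C=CC3=O)C2(C)C | intermediate
26 | salimabromide | CCc1c(Br)cc2c(c1Br)[C@H]1[C@@H]3OC(=O)[C@H]1[C@@](C)(C=CC3=O)C2(C)C | target

## Step count and least certain steps

Total: 13 steps. Longest linear sequence: 13 steps (1 → 26); 2, 7, 10 and 17 enter as purchased materials.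

Step 6 (key step). The boat transition state must accommodate the isopropenyl group on the inner position of C7 beneath the C1–C2 edge of the tether. The rearrangement may therefore be slower than desilylation, decomposition of the electron-rich ketene acetal, or a 1,5-hydrogen shift in the Z-diene on prolonged heating. The fallback keeps the bond construction but uses a rod-like inner substituent and builds C9 differently. It sets out from 9: Sonogashira coupling with (trimethylsilyl)acetylene should give the enyne lactone F1, the same enolisation–silylation–heating sequence should give the alkynyl acid F2, and K2CO3 in methanol should remove the silyl group to give the terminal alkyne F3. Zirconium-catalysed methylalumination of F3 (Me3Al, Cp2ZrCl2, then water) would put methyl on the internal alkyne carbon and return to the route at 14.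

Step 8. Hydrogen abstraction could also occur at C1 (tertiary, allylic, α to the ester) or at the isopropenyl methyl, and over-oxidation is possible, because the reagent distinguishes C–H bonds only by strength, polarity and access. The fallback brings the C4 oxygen in with the allyl unit instead of by C–H oxidation. It sets out from 1: Brown alkoxyallylboration with the (Z)-γ-(methoxymethoxy)allyl diisopinocampheylborane of the same pinene series should give the syn diol monoether F4. The operations of steps 2 to 7 on this series would give iodide F5, ester F6, lactone F7, dienyl lactone F8, acid F9 and methyl ester F10. DDQ in wet CH2Cl2 should then abstract hydride from the doubly allylic, oxygen-bearing C4–H of F10, and hydrolysis of the oxocarbenium ion returns to the route at 16. The C4 stereocentre is destroyed there, so its configuration does not matter.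

Step 9. The basic organometallic may deprotonate C1 (α to the ester and vinylogous to the ketone), which would erode the C1 configuration or isomerise the dienone. Facial selectivity may also be imperfect, because the face anti to the ester is the face that carries the C7 isopropenyl group. The fallback is a catalyst-controlled, non-basic arylation. It sets out from 16: rhodium(I)/BINAP-catalysed (Hayashi–Miyaura) addition of 3-ethylphenylboronic acid in aqueous dioxane without added base should give ketone F11, with the ligand enantiomer chosen so that catalyst and substrate preferences coincide. Kinetic enolisation of F11 towards C3 (LiHMDS, TMSCl, −78 °C) returns to the route at 19.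

Step 12. The arene may instead attack the protonated enone at C6 (also a six-membered closure) or react ortho to ethyl, and the cation may be diverted by reversible capture at the lactone carbonyl or by a 1,2-shift. The fallback forms the bond from an aryl halide instead of a cation. It sets out from 16: conjugate addition of 2-bromo-5-ethylphenylmagnesium chloride F12 (made by iodine–magnesium exchange on the corresponding aryl iodide) under the conditions of step 9 should give silyl enol ether F13. Rubottom oxidation as in step 10 gives hydroxy ketone F14 and lactonisation as in step 11 gives bromoaryl lactone F15. A 6-exo reductive Heck cyclisation of F15 onto the isopropenyl group (Pd(OAc)2, PPh3, HCO2Na, DMF) would create the quaternary C9 and return to the route at 25.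

Step 13. The second bromination, at the position between ethyl and the C2 attachment, may be slow or misdirected; bromine may add to the enone, or benzylic bromination may compete. The fallback carries the bromines in with the arene. It sets out from 16: conjugate addition of 2,4-dibromo-3-ethylphenylmagnesium chloride F16 (made by magnesiation of 1,3-dibromo-2-ethylbenzene with TMPMgCl·LiCl ortho to bromine) should give silyl enol ether F17. The operations of steps 10 and 11 give hydroxy ketone F18 and dibromoaryl lactone F19. The acid-mediated cyclialkylation of step 12, now para to ethyl and meta to both bromines, would return to the route at 26.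

## Further compounds

F1 | step 6 | (7S)-7-[(1Z)-2-methyl-4-(trimethylsilyl)but-1-en-3-yn-1-yl]-6,7-dihydrooxepin-2(3H)-one | O=C1CC=CC[C@@H](/C=C(/C)C#C[Si](C)(C)C)O1
F2 | step 6 | (1R,7R)-7-methyl-7-[(trimethylsilyl)ethynyl]cyclohepta-2,5-diene-1-carboxylic acid | OC(=O)[C@@H]1C=CCC=C[C@@]1(C)C#C[Si](C)(C)C
F3 | step 6 | (1R,7R)-7-ethynyl-7-methylcyclohepta-2,5-diene-1-carboxylic acid | OC(=O)[C@@H]1C=CCC=C[C@@]1(C)C#C
F4 | step 8 | (3R,4R)-3-(methoxymethoxy)hept-1-en-5-yn-4-ol | C=C[C@@H](OCOC)[C@H](O)C#CC
F5 | step 8 | (3R,4R,5Z)-6-iodo-3-(methoxymethoxy)hepta-1,5-dien-4-ol | C=C[C@@H](OCOC)[C@H](O)/C=C(/C)I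
F6 | step 8 | (3R,4R,5Z)-6-iodo-3-(methoxymethoxy)hepta-1,5-dien-4-yl but-3-enoate | C=C[C@@H](OCOC)[C@H](OC(=O)CC=C)/C=C(/C)I
F7 | step 8 | (6R,7R)-7-[(1Z)-2-iodoprop-1-en-1-yl]-6-(methoxymethoxy)-6,7-dihydrooxepin-2(3H)-one | O=C1CC=C[C@@H](OCOC)[C@@H](/C=C(/C)I)O1
F8 | step 8 | (6R,7R)-7-[(1Z)-2,3-dimethylbuta-1,3-dien-1-yl]-6-(methoxymethoxy)-6,7-dihydrooxepin-2(3H)-one | O=C1CC=C[C@@H](OCOC)[C@@H](/C=C(/C)C(C)=C)O1
F9 | step 8 | (1R,7R)-4-(methoxymethoxy)-7-methyl-7-(prop-1-en-2-yl)cyclohepta-2,5-diene-1-carboxylic acid (C4 configuration carried over from F4) | OC(=O)[C@@H]1C=C[C@@H](OCOC)C=C[C@@]1(C)C(C)=C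
F10 | step 8 | methyl (1R,7R)-4-(methoxymethoxy)-7-methyl-7-(prop-1-en-2-yl)cyclohepta-2,5-diene-1-carboxylate (C4 configuration carried over from F4) | COC(=O)[C@@H]1C=C[C@@H](OCOC)C=C[C@@]1(C)C(C)=C
F11 | step 9 | methyl (1R,2S,7R)-2-(3-ethylphenyl)-7-methyl-4-oxo-7-(prop-1-en-2-yl)cyclohept-5-ene-1-carboxylate | COC(=O)[C@@H]1[C@@H](c2cccc(CC)c2)CC(=O)C=C[C@@]1(C)C(C)=C
F12 | step 12 | 2-bromo-5-ethylphenylmagnesium chloride | CCc1ccc(Br)c([Mg]Cl)c1
F13 | step 12 | methyl (1R,2S,7R)-2-(2-bromo-5-ethylphenyl)-7-methyl-7-(prop-1-en-2-yl)-4-[(trimethylsilyl)oxy]cyclohepta-3,5-diene-1-carboxylate | COC(=O)[C@@H]1[C@@H](c2cc(CC)ccc2Br)C=C(O[Si](C)(C)C)C=C[C@@]1(C)C(C)=C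
F14 | step 12 | methyl (1R,2S,3S,7R)-2-(2-bromo-5-ethylphenyl)-3-hydroxy-7-methyl-4-oxo-7-(prop-1-en-2-yl)cyclohept-5-ene-1-carboxylate | COC(=O)[C@@H]1[C@@H](c2cc(CC)ccc2Br)[C@H](O)C(=O)C=C[C@@]1(C)C(C)=C
F15 | step 12 | (1R,2R,6S,9S)-9-(2-bromo-5-ethylphenyl)-2-methyl-2-(prop-1-en-2-yl)-7-oxabicyclo[4.2.1]non-3-ene-5,8-dione | CCc1ccc(Br)c(c1)[C@H]1[C@@H]2OC(=O)[C@H]1[C@@](C)(C=CC2=O)C(C)=C
F16 | step 13 | 2,4-dibromo-3-ethylphenylmagnesium chloride | CCc1c(Br)ccc([Mg]Cl)c1Br
F17 | step 13 | methyl (1R,2S,7R)-2-(2,4-dibromo-3-ethylphenyl)-7-methyl-7-(prop-1-en-2-yl)-4-[(trimethylsilyl)oxy]cyclohepta-3,5-diene-1-carboxylate | COC(=O)[C@@H]1[C@@H](c2ccc(Br)c(CC)c2Br)C=C(O[Si](C)(C)C)C=C[C@@]1(C)C(C)=C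
F18 | step 13 | methyl (1R,2S,3S,7R)-2-(2,4-dibromo-3-ethylphenyl)-3-hydroxy-7-methyl-4-oxo-7-(prop-1-en-2-yl)cyclohept-5-ene-1-carboxylate | COC(=O)[C@@H]1[C@@H](c2ccc(Br)c(CC)c2Br)[C@H](O)C(=O)C=C[C@@]1(C)C(C)=C
F19 | step 13 | (1R,2R,6S,9S)-9-(2,4-dibromo-3-ethylphenyl)-2-methyl-2-(prop-1-en-2-yl)-7-oxabicyclo[4.2.1]non-3-ene-5,8-dione | CCc1c(Br)ccc(c1Br)[C@H]1[C@@H]2OC(=O)[C@H]1[C@@](C)(C=CC2=O)C(C)=C
A1 | alternative 1 | tetralin-fused lactone carrying a vinyl group on C7 and an acryloyl group on C3 (ring-closing metathesis substrate) | CCc1c(Br)cc2c(c1Br)[C@H]1[C@@H](C(=O)C=C)OC(=O)[C@H]1[C@@](C)(C=C)C2(C)C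
A2 | alternative 2 | 1-bromo-7-ethyl-3,4,4-trimethyl-3,4-dihydronaphthalen-2(1H)-one (stereocentres not controlled) | CCc1ccc2c(c1)C(Br)C(=O)C(C)C2(C)C
A3 | alternative 2 | furan (4+3) adduct: benzo-fused bicyclo[4.3.1] core with C1 as bridging ketone and an oxygen bridge from C3 to C6 | CCc1ccc2c(c1)[C@H]1[C@@H]3O[C@@H](C=C3)[C@](C)(C1=O)C2(C)C
A4 | alternative 3 | (3S)-4-{4-ethyl-2-[(1Z)-penta-1,4-dien-1-yl]phenyl}-3,4-dimethyl-3-vinylpentanoyl chloride | CCc1ccc(c(c1)/C=C\CC=C)C(C)(C)[C@](C)(C=C)CC(=O)Cl
A5 | alternative 3 | tetralin-fused cyclobutanone (C1–C2 and C3–C8 bonds formed; allyl on C3, vinyl on C7) | CCc1ccc2c(c1)[C@H]1[C@@H](CC=C)C(=O)[C@H]1[C@@](C)(C=C)C2(C)C
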